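The five hydroquinone rings of the hexamer (rings B to F) are each disconnected at C1–C2, C3–C4 and C1–C6 into a chromium carbene, ethoxyacetylene and one CO ligand. The key step exploits the pattern of ring B: the ring-A aryloxy group sits on C4, para to the C1 oxygen, C2 and C6 are oxygenated, and C3 and C5 are unsubstituted. One benzannulation therefore closes ring B with all four oxygens in place and leaves C1–OH free to start the next ring. Its precursor is the pentacarbonylchromium carbene carrying a (Z)-2-ethoxyvinyl group and the 2,4,6-trimethoxyphenoxy group of ring A, assembled by acyloxy exchange. Four repeats and one global dealkylation finish the route.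

Key step: step 4

Assumption: compounds 1, 7 and 9 are bought (9 as a hexane solution); acyloxycarbene complex 6, which decomposes only on warming towards room temperature, is taken to keep as a CH2Cl2 solution at −78 °C under Ar for the whole sequence, and more can be made from the storable salt 5 in the same way; the Z geometry set by bromide 1 has no bearing on the product, since the ethoxy-bearing vinyl carbon loses its hydrogen when the new ring aromatises; chromium released after each annulation is counted as Cr2O3.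

Step 1
Reactants: 1 cis-1-bromo-2-ethoxyethylene [(Z)-1-bromo-2-ethoxyethene]; 2 chromium hexacarbonyl Cr(CO)6
Product: 5 tetramethylammonium pentacarbonyl[(Z)-3-ethoxyprop-2-enoyl]chromate, via (Z)-2-ethoxyvinyllithium 3 (not isolated), via lithium acylchromate 4 (not isolated)
Conditions: n-BuLi (slight deficiency), Et2O, −78 °C; Cr(CO)6, THF, −78 to 0 °C; Me4NBr, H2O, 0 °C
Reagents that add atoms: tetramethylammonium bromide, C[N+](C)(C)C.[Br-]
Why: Bromine–lithium exchange on the Z bromide is stereoretentive at −78 °C, and the vinyllithium should add to a CO ligand of Cr(CO)6 as in the Fischer carbene synthesis, the acylchromate being kept as its storable tetramethylammonium salt.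

Step 2
Reactants: 5 tetramethylammonium pentacarbonyl[(Z)-3-ethoxyprop-2-enoyl]chromate
Product: 6 pentacarbonyl[(Z)-2-ethoxyvinyl(pivaloyloxy)carbene]chromium
Conditions: PivCl, CH2Cl2, −40 °C, Ar; cold filtration from Me4NCl; solution kept at −78 °C
Reagents that add atoms: pivaloyl chloride, CC(C)(C)C(=O)Cl
Why: O-acylation of the acylchromate oxygen by pivaloyl chloride is the standard activation of the Fischer acyloxycarbene method, and the complex, stabilised by its donor 2-ethoxyvinyl group, should keep at −78 °C under argon so that one batch serves all five aryloxy exchanges.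

Step 3
Reactants: 6 pentacarbonyl[(Z)-2-ethoxyvinyl(pivaloyloxy)carbene]chromium (portion of the cold solution); 7 2,4,6-trimethoxyphenol
Product: 8 pentacarbonyl[(Z)-2-ethoxyvinyl(2,4,6-trimethoxyphenoxy)carbene]chromium
Conditions: CH2Cl2, −40 to 0 °C, Ar
Reagents that add atoms: none
Why: The carbene carbon of the acyloxycarbene complex behaves like the carbonyl of a mixed anhydride, so the electron-rich phenol should displace pivalate there (Fischer acyloxy exchange), the tert-butyl group shielding the competing acyl carbon.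

Step 4
Reactants: 8 aryloxy(2-ethoxyvinyl)carbene complex of ring A; 9 ethoxyacetylene
Product: 11 2,6-diethoxy-4-(2,4,6-trimethoxyphenoxy)phenol (rings A–B), via Cr(CO)3-bound rings A–B phenol 10 (not isolated)
Conditions: ethoxyacetylene (slight excess), THF (dilute), 50 °C, sealed vessel, Ar; then MeCN, air, rt
Reagents that add atoms: none
Why: Proposed new method: an aryloxy(2-alkoxyvinyl)carbene complex has not been annulated with an ynol ether, but the expected course is that of the Dötz benzannulation of alkenyl(alkoxy)- and alkenyl(aryloxy)carbene chromium complexes with terminal alkynes, the closest known reaction type. Loss of one cis CO from 8 (eased by the Z-ethoxy oxygen, which can hold the vacant site as a five-membered chelate) lets ethoxyacetylene coordinate and insert into Cr=C to form C3–C4, and CO insertion at the new carbene carbon forms C1–C2 and gives a chromium-bound dienylketene. Ring B closes by thermal 6π electrocyclisation of this dienylketene (C1–C6), the cyclohexadienone tautomerises to phenol complex 10, and air in MeCN releases 11; no stereocentre is formed. The selectivity needed is regiochemical, the alkyne CH carbon having to bond to the carbene carbon so that OEt ends up on C2, and it is secured twice: H is the smaller alkyne substituent, and the CH terminus is the nucleophilic end of the ynol ether, matched to the electrophilic carbene carbon. Phenol formation should win over five-membered ring closure without CO because alkenyl chromium complexes in THF take up CO reliably and the aryloxy group is a weaker donor than alkoxy or amino, which keeps the metal electron-poor. Should the ynol ether add to 8 before CO loss, the resulting dienyl(ethoxy)carbene is expected to enter the same ketene pathway.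

Step 5
Reactants: 6 pentacarbonyl[(Z)-2-ethoxyvinyl(pivaloyloxy)carbene]chromium (portion of the cold solution); 11 rings A–B phenol
Product: 12 pentacarbonyl{(Z)-2-ethoxyvinyl[2,6-diethoxy-4-(2,4,6-trimethoxyphenoxy)phenoxy]carbene}chromium
Conditions: CH2Cl2, −40 to 0 °C, Ar
Reagents that add atoms: none
Why: Phenol 11 has the same 2,6-dialkoxy environment as 7 and should displace pivalate at the carbene carbon in the same Fischer acyloxy exchange.

Step 6
Reactants: 12 carbene complex of rings A–B; 9 ethoxyacetylene
Product: 14 2,6-diethoxy-4-[2,6-diethoxy-4-(2,4,6-trimethoxyphenoxy)phenoxy]phenol (rings A–B–C), via Cr(CO)3-bound rings A–C phenol 13 (not isolated)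
Conditions: ethoxyacetylene (slight excess), THF (dilute), 50 °C, sealed vessel, Ar; then MeCN, air, rt
Reagents that add atoms: none
Why: Proposed new method: this is the same untested pairing of an aryloxy(2-ethoxyvinyl)carbene with an ynol ether as in step 4, expected to run through CO loss, regioselective alkyne insertion (C3–C4), CO insertion (C1–C2) and 6π electrocyclisation of the dienylketene (C1–C6) to close ring C, the closest known reaction type being the Dötz benzannulation of alkenyl(alkoxy)carbene chromium complexes with terminal alkynes.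

Step 7
Reactants: 6 pentacarbonyl[(Z)-2-ethoxyvinyl(pivaloyloxy)carbene]chromium (portion of the cold solution); 14 rings A–B–C phenol
Product: 15 pentacarbonylchromium (Z)-2-ethoxyvinyl carbene complex carrying the aryloxy group of phenol 14 on the carbene carbon
Conditions: CH2Cl2, −40 to 0 °C, Ar
Reagents that add atoms: none
Why: The reacting 2,6-diethoxyphenol terminus is unchanged from 11, so the Fischer acyloxy exchange should proceed as in step 5.

Step 8
Reactants: 15 carbene complex of rings A–C; 9 ethoxyacetylene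
Product: 17 2,6-diethoxy-4-{2,6-diethoxy-4-[2,6-diethoxy-4-(2,4,6-trimethoxyphenoxy)phenoxy]phenoxy}phenol (rings A–D), via Cr(CO)3-bound rings A–D phenol 16 (not isolated)
Conditions: ethoxyacetylene (slight excess), THF (dilute), 50 °C, sealed vessel, Ar; then MeCN, air, rt
Reagents that add atoms: none
Why: Proposed new method: the carbene–ynol ether–CO benzannulation of step 4 is repeated to close ring D by CO loss, alkyne insertion with the CH carbon on the carbene carbon, CO insertion and 6π electrocyclisation of the dienylketene, the closest known reaction type being the Dötz benzannulation of alkenyl(alkoxy)carbene chromium complexes with terminal alkynes.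

Step 9
Reactants: 6 pentacarbonyl[(Z)-2-ethoxyvinyl(pivaloyloxy)carbene]chromium (portion of the cold solution); 17 rings A–D phenol
Product: 18 pentacarbonylchromium (Z)-2-ethoxyvinyl carbene complex carrying the aryloxy group of phenol 17 on the carbene carbon
Conditions: CH2Cl2, −40 to 0 °C, Ar
Reagents that add atoms: none
Why: The same Fischer acyloxy exchange at the highly electrophilic acyloxycarbene carbon should apply, the nucleophilic terminus being the same 2,6-diethoxyphenol unit.

Step 10
Reactants: 18 carbene complex of rings A–D; 9 ethoxyacetylene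
Product: 20 2,6-diethoxy-4-(2,6-diethoxy-4-{2,6-diethoxy-4-[2,6-diethoxy-4-(2,4,6-trimethoxyphenoxy)phenoxy]phenoxy}phenoxy)phenol (rings A–E), via Cr(CO)3-bound rings A–E phenol 19 (not isolated)
Conditions: ethoxyacetylene (slight excess), THF (dilute), 50 °C, sealed vessel, Ar; then MeCN, air, rt
Reagents that add atoms: none
Why: Proposed new method: ring E is closed by the same carbene–ynol ether–CO benzannulation as in step 4 (CO loss, regioselective alkyne insertion, CO insertion, 6π electrocyclisation of the dienylketene, tautomerisation), the closest known reaction type being the Dötz benzannulation of alkenyl(alkoxy)carbene chromium complexes with terminal alkynes.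

Step 11
Reactants: 6 pentacarbonyl[(Z)-2-ethoxyvinyl(pivaloyloxy)carbene]chromium (portion of the cold solution); 20 rings A–E phenol
Product: 21 pentacarbonylchromium (Z)-2-ethoxyvinyl carbene complex carrying the aryloxy group of phenol 20 on the carbene carbon
Conditions: CH2Cl2, −40 to 0 °C, Ar
Reagents that add atoms: none
Why: Fischer acyloxy exchange at the carbene carbon should again install the oligomeric aryloxy group, since only the terminal phenol takes part.

Step 12
Reactants: 21 carbene complex of rings A–E; 9 ethoxyacetylene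
Product: 23 2,6-diethoxy-4-[2,6-diethoxy-4-(2,6-diethoxy-4-{2,6-diethoxy-4-[2,6-diethoxy-4-(2,4,6-trimethoxyphenoxy)phenoxy]phenoxy}phenoxy)phenoxy]phenol (rings A–F), via Cr(CO)3-bound rings A–F phenol 22 (not isolated)
Conditions: ethoxyacetylene (slight excess), THF (dilute), 50 °C, sealed vessel, Ar; then MeCN, air, rt
Reagents that add atoms: none
Why: Proposed new method: the final carbene–ynol ether–CO benzannulation closes ring F as in step 4 and delivers its central C4–OH directly from the CO ligand, the closest known reaction type being the Dötz benzannulation of alkenyl(alkoxy)carbene chromium complexes with terminal alkynes.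

Step 13
Reactants: 23 rings A–F phenol
Product: 24 5-[2,6-dihydroxy-4-(2,6-dihydroxy-4-{2,6-dihydroxy-4-[2,6-dihydroxy-4-(2,4,6-trihydroxyphenoxy)phenoxy]phenoxy}phenoxy)phenoxy]benzene-1,2,3-triol (target, CNP0187343.0)
Conditions: BBr3 (large excess), CH2Cl2, −78 °C to rt, Ar; then degassed H2O, 0 °C
Reagents that add atoms: none
Why: BBr3 dealkylation should cleave all three methyl and ten ethyl aryl ethers by bromide attack at the alkyl carbon, while the diaryl ether links, which offer no sp3 carbon, stay intact.

Compound list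
1 | cis-1-bromo-2-ethoxyethylene, (Z)-1-bromo-2-ethoxyethene | CCO/C=C\Br | starting material
2 | chromium hexacarbonyl, Cr(CO)6 | O=C=[Cr](=C=O)(=C=O)(=C=O)(=C=O)=C=O | starting material
3 | (Z)-2-ethoxyvinyllithium | CCO/C=C\[Li] | intermediate
4 | lithium pentacarbonyl[(Z)-3-ethoxyprop-2-enoyl]chromate | [Li+].[O-]C(/C=C\OCC)=[Cr](=C=O)(=C=O)(=C=O)(=C=O)=C=O | intermediate
5 | tetramethylammonium pentacarbonyl[(Z)-3-ethoxyprop-2-enoyl]chromate | C[N+](C)(C)C.[O-]C(/C=C\OCC)=[Cr](=C=O)(=C=O)(=C=O)(=C=O)=C=O | intermediate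
6 | pentacarbonyl[(Z)-2-ethoxyvinyl(pivaloyloxy)carbene]chromium | CC(C)(C)C(=O)OC(/C=C\OCC)=[Cr](=C=O)(=C=O)(=C=O)(=C=O)=C=O | intermediate
7 | 2,4,6-trimethoxyphenol | COc1cc(OC)c(O)c(OC)c1 | starting material
8 | pentacarbonyl[(Z)-2-ethoxyvinyl(2,4,6-trimethoxyphenoxy)carbene]chromium | O=C=[Cr](=C=O)(=C=O)(=C=O)(=C=O)=C(/C=C\OCC)Oc1c(OC)cc(OC)cc1OC | intermediate
9 | ethoxyacetylene | CCOC#C | starting material
10 | tricarbonylchromium complex of 11, η6 on ring B (metal fragment written dot-separated) | COc1cc(OC)c(Oc2cc(OCC)c(O)c(OCC)c2)c(OC)c1.O=C=[Cr](=C=O)=C=O | intermediate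
11 | 2,6-diethoxy-4-(2,4,6-trimethoxyphenoxy)phenol (rings A–B) | COc1cc(OC)c(Oc2cc(OCC)c(O)c(OCC)c2)c(OC)c1 | intermediate
12 | pentacarbonyl{(Z)-2-ethoxyvinyl[2,6-diethoxy-4-(2,4,6-trimethoxyphenoxy)phenoxy]carbene}chromium | O=C=[Cr](=C=O)(=C=O)(=C=O)(=C=O)=C(/C=C\OCC)Oc1c(OCC)cc(Oc2c(OC)cc(OC)cc2OC)cc1OCC | intermediate
13 | tricarbonylchromium complex of 14, η6 on ring C (metal fragment written dot-separated) | COc1cc(OC)c(Oc2cc(OCC)c(Oc3cc(OCC)c(O)c(OCC)c3)c(OCC)c2)c(OC)c1.O=C=[Cr](=C=O)=C=O | intermediate
14 | 2,6-diethoxy-4-[2,6-diethoxy-4-(2,4,6-trimethoxyphenoxy)phenoxy]phenol (rings A–B–C) | COc1cc(OC)c(Oc2cc(OCC)c(Oc3cc(OCC)c(O)c(OCC)c3)c(OCC)c2)c(OC)c1 | intermediate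
15 | pentacarbonylchromium (Z)-2-ethoxyvinyl carbene complex with the aryloxy group of 14 on the carbene carbon | O=C=[Cr](=C=O)(=C=O)(=C=O)(=C=O)=C(/C=C\OCC)Oc1c(OCC)cc(Oc2c(OCC)cc(Oc3c(OC)cc(OC)cc3OC)cc2OCC)cc1OCC | intermediate
16 | tricarbonylchromium complex of 17, η6 on ring D (metal fragment written dot-separated) | COc1cc(OC)c(Oc2cc(OCC)c(Oc3cc(OCC)c(Oc4cc(OCC)c(O)c(OCC)c4)c(OCC)c3)c(OCC)c2)c(OC)c1.O=C=[Cr](=C=O)=C=O | intermediate
17 | 2,6-diethoxy-4-{2,6-diethoxy-4-[2,6-diethoxy-4-(2,4,6-trimethoxyphenoxy)phenoxy]phenoxy}phenol (rings A–D) | COc1cc(OC)c(Oc2cc(OCC)c(Oc3cc(OCC)c(Oc4cc(OCC)c(O)c(OCC)c4)c(OCC)c3)c(OCC)c2)c(OC)c1 | intermediate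
18 | pentacarbonylchromium (Z)-2-ethoxyvinyl carbene complex with the aryloxy group of 17 on the carbene carbon | O=C=[Cr](=C=O)(=C=O)(=C=O)(=C=O)=C(/C=C\OCC)Oc1c(OCC)cc(Oc2c(OCC)cc(Oc3c(OCC)cc(Oc4c(OC)cc(OC)cc4OC)cc3OCC)cc2OCC)cc1OCC | intermediate
19 | tricarbonylchromium complex of 20, η6 on ring E (metal fragment written dot-separated) | COc1cc(OC)c(Oc2cc(OCC)c(Oc3cc(OCC)c(Oc4cc(OCC)c(Oc5cc(OCC)c(O)c(OCC)c5)c(OCC)c4)c(OCC)c3)c(OCC)c2)c(OC)c1.O=C=[Cr](=C=O)=C=O | intermediate
20 | 2,6-diethoxy-4-(2,6-diethoxy-4-{2,6-diethoxy-4-[2,6-diethoxy-4-(2,4,6-trimethoxyphenoxy)phenoxy]phenoxy}phenoxy)phenol (rings A–E) | COc1cc(OC)c(Oc2cc(OCC)c(Oc3cc(OCC)c(Oc4cc(OCC)c(Oc5cc(OCC)c(O)c(OCC)c5)c(OCC)c4)c(OCC)c3)c(OCC)c2)c(OC)c1 | intermediate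
21 | pentacarbonylchromium (Z)-2-ethoxyvinyl carbene complex with the aryloxy group of 20 on the carbene carbon | O=C=[Cr](=C=O)(=C=O)(=C=O)(=C=O)=C(/C=C\OCC)Oc1c(OCC)cc(Oc2c(OCC)cc(Oc3c(OCC)cc(Oc4c(OCC)cc(Oc5c(OC)cc(OC)cc5OC)cc4OCC)cc3OCC)cc2OCC)cc1OCC | intermediate
22 | tricarbonylchromium complex of 23, η6 on ring F (metal fragment written dot-separated) | COc1cc(OC)c(Oc2cc(OCC)c(Oc3cc(OCC)c(Oc4cc(OCC)c(Oc5cc(OCC)c(Oc6cc(OCC)c(O)c(OCC)c6)c(OCC)c5)c(OCC)c4)c(OCC)c3)c(OCC)c2)c(OC)c1.O=C=[Cr](=C=O)=C=O | intermediate
23 | 2,6-diethoxy-4-[2,6-diethoxy-4-(2,6-diethoxy-4-{2,6-diethoxy-4-[2,6-diethoxy-4-(2,4,6-trimethoxyphenoxy)phenoxy]phenoxy}phenoxy)phenoxy]phenol (rings A–F) | COc1cc(OC)c(Oc2cc(OCC)c(Oc3cc(OCC)c(Oc4cc(OCC)c(Oc5cc(OCC)c(Oc6cc(OCC)c(O)c(OCC)c6)c(OCC)c5)c(OCC)c4)c(OCC)c3)c(OCC)c2)c(OC)c1 | intermediate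
24 | 5-[2,6-dihydroxy-4-(2,6-dihydroxy-4-{2,6-dihydroxy-4-[2,6-dihydroxy-4-(2,4,6-trihydroxyphenoxy)phenoxy]phenoxy}phenoxy)phenoxy]benzene-1,2,3-triol | Oc1cc(O)c(Oc2cc(O)c(Oc3cc(O)c(Oc4cc(O)c(Oc5cc(O)c(Oc6cc(O)c(O)c(O)c6)c(O)c5)c(O)c4)c(O)c3)c(O)c2)c(O)c1 | target

Totals
Total step count: 13. Longest linear sequence: 13 steps (steps 1 to 13; the single batch of 6 from step 2 is drawn on in steps 3, 5, 7, 9 and 11).

Steps most likely to fail

1. Step 4. After alkyne uptake the donor-substituted vinylcarbene may close to a five-membered ring without taking up CO, or stall as a stabilised dienylcarbene. The freed phenol may also swap aryloxy groups with unreacted carbene complex. Fallback, setting out from 7 and returning at 11: 1,3-diethoxybenzene is lithiated between its two ethoxy groups (n-BuLi, THF), borylated with B(OMe)3 and oxidised with H2O2 and NaOH to 2,6-diethoxyphenol F1. Para-bromination with NBS gives 4-bromo-2,6-diethoxyphenol F2, and benzylation (BnBr, K2CO3, DMF) gives 2-(benzyloxy)-5-bromo-1,3-diethoxybenzene F3. Ullmann ether coupling of 7 with F3 (CuI, N,N-dimethylglycine, Cs2CO3, dioxane, 100 °C) should give 2-(benzyloxy)-1,3-diethoxy-5-(2,4,6-trimethoxyphenoxy)benzene F4. Hydrogenolysis (H2, Pd/C, EtOAc) then gives 11.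

2. Step 6. The first repeat must tolerate a bulkier and more electron-rich aryloxy group, and aryloxy transfer between the product phenol and remaining carbene complex would scramble chain lengths. Fallback, setting out from 11 and returning at 14: Buchwald–Hartwig C–O coupling of 11 with 2-(benzyloxy)-5-bromo-1,3-diethoxybenzene F3, prepared as in the first fallback (Pd(OAc)2, t-BuXPhos, K3PO4, toluene, 100 °C), should give the benzyl ether of the rings A–B–C phenol F5. Hydrogenolysis (H2, Pd/C, EtOAc) then gives 14.

3. Step 12. At the pentamer stage the annulation runs at low molar concentration, so thermal decay of the carbene complex and loss of its aryloxy group have time to compete with alkyne uptake. Fallback, setting out from 20 and returning at 24: Ullmann ether coupling of 20 with commercial 5-bromo-1,2,3-trimethoxybenzene (CuI, N,N-dimethylglycine, Cs2CO3, dioxane, 100 °C) should give the fully alkylated rings A–F hexamer ending in a 3,4,5-trimethoxyphenyl group F6. BBr3 in CH2Cl2 then cleaves all fourteen alkyl ethers to give 24 directly.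

Further compounds
F1 | step 4 | 2,6-diethoxyphenol | CCOc1cccc(OCC)c1O
F2 | step 4 | 4-bromo-2,6-diethoxyphenol | CCOc1cc(Br)cc(OCC)c1O
F3 | step 4 | 2-(benzyloxy)-5-bromo-1,3-diethoxybenzene | CCOc1cc(Br)cc(OCC)c1OCc1ccccc1
F4 | step 4 | 2-(benzyloxy)-1,3-diethoxy-5-(2,4,6-trimethoxyphenoxy)benzene | COc1cc(OC)c(Oc2cc(OCC)c(OCc3ccccc3)c(OCC)c2)c(OC)c1
F5 | step 6 | benzyl ether of rings A–B–C phenol 14 | COc1cc(OC)c(Oc2cc(OCC)c(Oc3cc(OCC)c(OCc4ccccc4)c(OCC)c3)c(OCC)c2)c(OC)c1
F6 | step 12 | rings A–F hexamer ending in a 3,4,5-trimethoxyphenyl group | COc1cc(OC)c(Oc2cc(OCC)c(Oc3cc(OCC)c(Oc4cc(OCC)c(Oc5cc(OCC)c(Oc6cc(OC)c(OC)c(OC)c6)c(OCC)c5)c(OCC)c4)c(OCC)c3)c(OCC)c2)c(OC)c1
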